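**Easy step.** Start where a single portion stands in the flask: up to 12 min, each reading is that portion's Qc as a fraction of the whole charge. Blue and amber agree about as closely as the scatter allows, so average them and treat the portions as independent: 4.70% at age 6.00 min, 6.30% at age 12.0 min.

| setting | blue | amber | delta | eta | alpha |
|---|---|---|---|---|---|
| Qa | 0.50 M (in portions, 3) | 2 M (in portions, 3) | 1.0 M (in portions, 3) | 1.0 M (in portions, 3) | 1.0 M (in portions, 3) |
| Qe | 0.020 M | 0.020 M | 0.0200 M | 0.0200 M | 0.0200 M |
| remark | run made earlier; portions every 12 min | run made earlier; portions every 12 min | the portions of Qa follow each other after 12 min, the first at the start | the portions of Qa follow each other after 20 min, the first at the start | the portions of Qa follow each other after 25 min, the first at the start |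
| time |  |  | 50 min | 50 min | 50 min |

| run | time / min | Qc / % |
|---|---|---|
| blue | 2.50 | 1.3 |
| blue | 6.00 | 4.6 |
| blue | 12.0 | 5.9 |
| blue | 30.0 | 13.4 |
| amber | 2.50 | 1.9 |
| amber | 6.00 | 4.8 |
| amber | 12.0 | 6.7 |
| amber | 30.0 | 13.1 |

(each reading ± 0.3 percentage points)

- amount of Qc at the end, in percent of the Qa charged for delta, eta, alpha, in this order
- how the row runs (rises all the way / rises, then falls / falls, then rises / hardly changes / falls all the way)

- "hardly changes" means that all values lie within two and a half points (for a concentration: within two and a half percent of the largest)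

**Two times.** Read the rise time of a portion's Qc from that pair, as for a saturating climb: 5.57 min. Now take the reading at 30.0 min, averaged to 13.2%. Subtract the youngest portion, aged 6.00 min. The two older ones then hold 4.28% each, at mean age 24.0 min, which is less than 6.30%. So old portions lose Qc. Call the exponential time of that loss the fade time: 30.9 min. It is longer than the rise, by a factor of 5.55, so, as read from these runs, each portion gives a hump topping near 11.6 min.

**My row.** Sum one term per portion by age. The last portions end at ages 26.0 min, 10.0 min and 0 min: past the top, near it, and unborn. Interpolate eta's youngest between the readings. I get 8.57%, 11.1% and 5.98%: up, then down.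

The forecast differs, with 19.3%, 15.5%, 13.6%, falls all the way: “Late portions miss the active period”.

**The flask.** It gives 7.60%, 11.3%, 5.49%: rises, then falls.

    Qa → Qb (k = 0.240 min⁻¹)
    Qb ⇌ Qc (K = 1.16, k = 0.121 min⁻¹)
    Qb ⇌ Qd (K = 2.12, k = 0.0690 min⁻¹)
    Qb + Qe → Qh (k = 2.27 M⁻¹ min⁻¹)
    Qc → Qf (k = 0.0984 min⁻¹)
    Qb → Qg (k = 0.00832 min⁻¹)

**Fade carried.** Alpha holds 3.68% Qc at 25.0 min; fade that once and add a fresh copy, and you get 5.32% against 5.49%. In delta, fade the 10.5% standing at 24.0 min to the end, and add the last portion, aged 26.0 min by then, taken from alpha's figure at 25.0 min and faded the remaining 1.00 min: 8.08% against 7.60%. Take away the step from Qc to Qf, the largest single effect on alpha's final Qc, and alpha ends at 18.5%, not 5.49%.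

The runs come from a simulation for substances that don't exist; scatter was added.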